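**Retrosynthetic overview**
1. Target 24 ⇐ trimethyl ester 23 (thiolate demethylation, desilylation, C6 equilibration) ⇐ alkynyl ketone 20; ring D by ketyl–alkyne closure of C13–C16.
2. 20 ⇐ ABC ketone 17; ring C by intramolecular Michael addition (C8–C14) of a methyl ketone tethered at C9 onto a Δ6(8) enoate, the C8 allyl group coming from triflate/Stille coupling and the C9 chain from dianion alkylation of AB β-keto ester 7.
3. 7 ⇐ keto diester 3 + dimethyl itaconate 4 in one operation: Michael (C1–C2), Michael (C5–C10, closes ring A), Dieckmann (C6–C8, closes ring B); 3 ⇐ methyl 2-methylacetoacetate + methyl propiolate (sets C4).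
4. Enabling feature: C5 is the shared β-carbon of the three carboxyl-bearing carbons C4 (C19), C6 (C7) and C10 (C20), C3 is the acetoacetate ketone and C8 is 1,3 to C7, so rings A and B are a latent 1,5-/1,3-dicarbonyl (Michael/Dieckmann) array with every carboxyl already at its final oxidation level.
5. Ring order: A → B (same flask) → C → D.

Key step: step 2

Remark: atom numbers (C1–C20) and α/β of all intermediates follow the gibberellane skeleton of the target (β = face of H-5, H-9 and 3-OH; C19 and C20 are α); the sense of induction of the phase-transfer catalyst in step 1 is assumed to be selectable through the choice of pseudoenantiomer.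

**Step 1**
Reactants: 1 methyl 2-methyl-3-oxobutanoate; 2 methyl propiolate
Product: 3 dimethyl (2E,4S)-4-acetyl-4-methylpent-2-enedioate
Conditions: O-allyl-N-(9-anthracenylmethyl)cinchonidinium or -cinchoninium bromide (10 mol %; the pseudoenantiomer that gives (S)-3), Cs2CO3 (20 mol %), toluene, −40 °C; then PBu3 (10 mol %), CH2Cl2, 20 °C
Reagents that add atoms: none
Why: Michael addition of the α-methyl β-keto ester to the ynoate under chiral ion-pair (phase-transfer) catalysis should create the quaternary C4 as (S), and reversible phosphine addition should converge the E/Z mixture to the E enoate.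

**Step 2**
Reactants: 3 keto diester; 4 dimethyl itaconate
Product: 7 AB-ring β-keto triester, via acyclic C10 ester enolate 5 (not isolated), via ring-A C6 ester enolate 6 (not isolated)
Conditions: LiN(SiMe3)2 (1.05 equiv), THF, −78 °C; 4, −78 → −20 °C; AcOH, −78 °C
Reagents that add atoms: none
Why: Kinetic deprotonation of 3 can only occur at the acetyl CH3 (C2; C4 is quaternary and there is no γ-H), and this enolate adds to the CH2 terminus of 4 (Michael addition, C1–C2) to give ester enolate 5 at C10; 5 closes ring A by 6-exo-trig Michael addition to C5 of the E-enoate, which forms the C5–C10 bond, and the new C6 ester enolate 6 closes ring B by 5-exo-trig Dieckmann condensation on the CH2CO2Me carbonyl (C8) with loss of methoxide, the β-keto ester enolate being the thermodynamic sink. The closest known reaction type is the Michael–Michael–ring-closure (Michael–Dieckmann) annulation of ketone enolates with acrylates. C5 and C10 are controlled by the preset C4: in the chair-like transition state the C18 methyl, the C9 arm and the acceptor arm should be equatorial while the flat C19 ester and the enolate carbon C20 are syn-axial on the α face and can share lithium, so H-5 ends anti and C20 syn to C19, and the then trans-diequatorial C6 and C9 arms give the trans-fused bicycle. C6, lying between two carbonyls, equilibrates to the 6β ester. The step needs the conjugate addition of 5 to outrun Claisen attack on C19 and proton transfer; the low temperature, the six-membered intramolecular closure and the E geometry (C7 out of reach of C2 and C10) are meant to secure this, and 6 has only the C8 carbonyl within five-membered reach.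

**Step 3**
Reactants: 7 AB-ring β-keto triester
Product: 8 3β-alcohol
Conditions: NaH (1.05 equiv), THF, 0 °C; then LiBH(s-Bu)3 (1.2 equiv), −78 °C; AcOH, −78 °C
Reagents that add atoms: none
Why: Irreversible deprotonation of the β-keto ester by NaH masks the C8 ketone as its enolate, and the bulky trialkylborohydride should then reduce the C3 ketone along the equatorial trajectory, away from the axial H-1β and H-5β, to give the axial 3β-alcohol (hindered-hydride ketone reduction).

**Step 4**
Reactants: 8 3β-alcohol
Product: 10 3-O-TBS β-keto triester, via bis-silyl enol ether 9 (not isolated)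
Conditions: TBSOTf (2.5 equiv), 2,6-lutidine, CH2Cl2, 0 °C; then citric acid, MeOH–H2O, 20 °C
Reagents that add atoms: tert-butyldimethylsilyl triflate, CC(C)(C)[Si](C)(C)OS(=O)(=O)C(F)(F)F
Why: Silyl triflate silylation protects the hindered axial alcohol (blocking later retro-aldol at C3–C4); the enol silyl ether formed at the β-keto ester is cleaved by the mild acid while the secondary TBS ether survives.

**Step 5**
Reactants: 10 3-O-TBS β-keto triester; 11 2-(2-bromoethyl)-2-methyl-1,3-dioxolane
Product: 12 C9-alkylated β-keto triester (9-epi)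
Conditions: LiN(i-Pr)2 (2.2 equiv), THF, −78 → 0 °C; 11, DMPU, 0 °C; AcOH
Reagents that add atoms: none
Why: γ-Alkylation of a β-keto ester dianion: after C6–H the only remaining acidic site is C9, whose carbanion alkylates with the primary bromide, expected anti to the axial C20 ester (chain β); this C9 configuration is corrected in step 6.

**Step 6**
Reactants: 12 C9-alkylated β-keto triester (9-epi)
Product: 13 C9-corrected β-keto triester
Conditions: LiN(i-Pr)2 (2.5 equiv), THF–DMPU, −78 → 0 °C; then AcOH, −78 °C
Reagents that add atoms: none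
Why: Epimerisation by deprotonation and kinetic protonation: re-formation of the dianion planarises C9, and protonation from the same open β face (anti to the axial C20 ester) should leave H-9 β and the side chain α, the arrangement that also places C11 next to the flat ester and not next to C1.

**Step 7**
Reactants: 13 C9-corrected β-keto triester
Product: 14 enol triflate
Conditions: NaH, THF, 0 °C; PhNTf2, 20 °C
Reagents that add atoms: N-phenylbis(trifluoromethanesulfonimide), O=S(=O)(N(c1ccccc1)S(=O)(=O)C(F)(F)F)C(F)(F)F
Why: Only C6–H is acidic enough for NaH, and O-sulfonylation of the β-keto ester enolate gives the Δ6(8) vinyl triflate without touching C9.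

**Step 8**
Reactants: 14 enol triflate
Product: 15 8-allyl enoate
Conditions: allylSnBu3, Pd(PPh3)4 (5 mol %), LiCl, THF, 65 °C
Reagents that add atoms: allyltributylstannane, C=CC[Sn](CCCC)(CCCC)CCCC
Why: Stille cross-coupling of the activated β-triflyloxy enoate installs C15–C17 at C8 under neutral conditions that leave the allylic C9 centre, the ketal and the silyl ether untouched.

**Step 9**
Reactants: 15 8-allyl enoate
Product: 16 methyl ketone
Conditions: PPTS (cat.), THF–H2O, 45 °C
Reagents that add atoms: water, O
Why: Mild acid-catalysed ketal hydrolysis unmasks the C13 ketone; the TBS ether, the esters and the skipped diene tolerate these conditions.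

**Step 10**
Reactants: 16 methyl ketone
Product: 17 ABC tricyclic ketone
Conditions: LiN(SiMe3)2 (1.1 equiv), THF, −78 → −20 °C; AcOH, −78 °C
Reagents that add atoms: none
Why: Kinetic enolisation of the methyl ketone at CH3 (C14) and intramolecular 6-exo-trig Michael addition to the tetrasubstituted enoate closes ring C and makes C8 quaternary; the nucleophile is tethered to the α face at C9, so C14 must bond on that face (cis B/C junction, allyl β), while C6 is protonated from the open β face and is expected mainly as the 6α ester, to be set in step 14.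

**Step 11**
Reactants: 17 ABC tricyclic ketone
Product: 19 aldehyde, via secondary ozonide 18 (not isolated)
Conditions: O3, CH2Cl2, −78 °C; then Me2S, −78 → 20 °C
Reagents that add atoms: ozone, O=[O+][O-]
Why: Ozonolysis with reductive work-up cleaves the only C=C bond of 17 to the C16 aldehyde.

**Step 12**
Reactants: 19 aldehyde
Product: 20 alkynyl ketone
Conditions: dimethyl (1-diazo-2-oxopropyl)phosphonate, K2CO3, MeOH, 0 °C
Reagents that add atoms: dimethyl (1-diazo-2-oxopropyl)phosphonate, COP(=O)(OC)C(=[N+]=[N-])C(C)=O
Why: Seyferth–Gilbert homologation with the Ohira–Bestmann reagent converts the aldehyde into the terminal alkyne (C17 from the reagent); the hindered ketone reacts far more slowly and the low temperature should limit aldol side reactions.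

**Step 13**
Reactants: 20 alkynyl ketone
Product: 21 tetracyclic 13-ol (6-epi series)
Conditions: SmI2, HMPA, t-BuOH, THF, 0 °C
Reagents that add atoms: none
Why: Ketyl–alkyne reductive cyclisation: the C13 ketyl adds 5-exo-dig to C16 and the vinyl radical is reduced and protonated, giving the bridgehead tertiary alcohol and the exocyclic methylene; the C13 configuration is dictated by the bicyclo[3.2.1]octane bridge and the esters are inert to SmI2 under these conditions.

**Step 14**
Reactants: 21 tetracyclic 13-ol (6-epi series)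
Product: 22 3-O-TBS trimethyl ester of the target
Conditions: NaOMe (cat.), MeOH, 45 °C
Reagents that add atoms: none
Why: Base-mediated epimerisation at the only enolisable stereocentre (C6) should converge any C6 mixture on the thermodynamically preferred 6β ester, trans to the C4 side of C5; with C13 no longer a ketone, retro-Michael opening of ring C is closed off.

**Step 15**
Reactants: 22 3-O-TBS trimethyl ester of the target
Product: 23 trimethyl ester of the target
Conditions: HF·pyridine, pyridine, THF, 0 → 20 °C
Reagents that add atoms: none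
Why: Fluoride-mediated desilylation under buffered conditions cleaves the Si–O bond without the strong acid that could rearrange the tertiary allylic alcohol or the strong base that could trigger retro-aldol at C3.

**Step 16**
Reactants: 23 trimethyl ester of the target
Product: 24 target gibberellin
Conditions: LiSPr, HMPA, 25 °C; then dilute HCl, 0 °C
Reagents that add atoms: none
Why: Thiolate demethylation by bimolecular nucleophilic substitution attacks the O–CH3 carbons, so the hindered C19 and C20 esters are cleaved as readily as C7, and the carboxylates formed cannot epimerise at C6.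

**Compound list**
1 | methyl 2-methyl-3-oxobutanoate | CC(=O)C(C)C(=O)OC | starting material
2 | methyl propiolate (methyl prop-2-ynoate) | C#CC(=O)OC | starting material
3 | dimethyl (2E,4S)-4-acetyl-4-methylpent-2-enedioate (C2–C7, C18, C19) | CC(=O)[C@@](C)(C(=O)OC)/C=C/C(=O)OC | intermediate
4 | dimethyl itaconate (dimethyl 2-methylidenebutanedioate; C1, C8–C10, C20) | C=C(CC(=O)OC)C(=O)OC | starting material
5 | lithium ester enolate at C10 of the acyclic Michael adduct of 3 and 4 | COC(=O)CC(CCC(=O)[C@@](C)(C(=O)OC)/C=C/C(=O)OC)=C([O-])OC.[Li+] | intermediate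
6 | lithium ester enolate at C6 of the ring-A cyclohexanone (3-oxo, 4β-Me, 4α-CO2Me, 5β-H, 10α-CO2Me, 10-CH2CO2Me) | COC(=O)C[C@]1(C(=O)OC)CCC(=O)[C@@](C)(C(=O)OC)[C@H]1C=C([O-])OC.[Li+] | intermediate
7 | trimethyl 7-methyl-2,6-dioxooctahydro-1H-indene-1,3a,7-tricarboxylate, trans-fused (gibberellane numbering: 3,8-dioxo, 4β-Me, 4α-CO2Me, 5β-H, 6β-CO2Me, 10α-CO2Me) | O=C1C[C@]2(C(=O)OC)CCC(=O)[C@@](C)(C(=O)OC)[C@H]2[C@@H]1C(=O)OC | intermediate
8 | 3β-hydroxy analogue of 7 (axial OH, cis to C18) | O=C1C[C@]2(C(=O)OC)CC[C@H](O)[C@@](C)(C(=O)OC)[C@H]2[C@@H]1C(=O)OC | intermediate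
9 | 3-O-TBS ether of 8 with the β-keto ester as its 8-O-TBS Δ6(8) enol ether | COC(=O)C1=C(O[Si](C)(C)C(C)(C)C)C[C@]2(C(=O)OC)CC[C@H](O[Si](C)(C)C(C)(C)C)[C@@](C)(C(=O)OC)[C@H]21 | intermediate
10 | 3β-O-TBS ether of 8 | O=C1C[C@]2(C(=O)OC)CC[C@H](O[Si](C)(C)C(C)(C)C)[C@@](C)(C(=O)OC)[C@H]2[C@@H]1C(=O)OC | intermediate
11 | 2-(2-bromoethyl)-2-methyl-1,3-dioxolane | CC1(CCBr)OCCO1 | starting material
12 | 10 bearing the 2-(2-methyl-1,3-dioxolan-2-yl)ethyl chain (C11, C12, C13, C14) at C9 on the β face (9-epi, H-9α) | O=C1[C@H](CCC3(C)OCCO3)[C@]2(C(=O)OC)CC[C@H](O[Si](C)(C)C(C)(C)C)[C@@](C)(C(=O)OC)[C@H]2[C@@H]1C(=O)OC | intermediate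
13 | C9 epimer of 12 (chain α, H-9β) | O=C1[C@@H](CCC3(C)OCCO3)[C@]2(C(=O)OC)CC[C@H](O[Si](C)(C)C(C)(C)C)[C@@](C)(C(=O)OC)[C@H]2[C@@H]1C(=O)OC | intermediate
14 | Δ6(8) enol triflate of 13 (8-OTf, 6-CO2Me) | FC(F)(F)S(=O)(=O)OC=1[C@@H](CCC3(C)OCCO3)[C@]2(C(=O)OC)CC[C@H](O[Si](C)(C)C(C)(C)C)[C@@](C)(C(=O)OC)[C@H]2C=1C(=O)OC | intermediate
15 | 8-allyl Δ6(8) enoate (ketal side chain at C9α) | C=CCC=1[C@@H](CCC3(C)OCCO3)[C@]2(C(=O)OC)CC[C@H](O[Si](C)(C)C(C)(C)C)[C@@](C)(C(=O)OC)[C@H]2C=1C(=O)OC | intermediate
16 | 8-allyl Δ6(8) enoate with the 3-oxobutyl chain at C9α | C=CCC=1[C@@H](CCC(C)=O)[C@]2(C(=O)OC)CC[C@H](O[Si](C)(C)C(C)(C)C)[C@@](C)(C(=O)OC)[C@H]2C=1C(=O)OC | intermediate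
17 | ABC tricyclic 13-ketone: 8β-allyl, C14 α (cis B/C), H-9β, 6α-CO2Me (6-epi), 3β-OTBS | C=CC[C@]12CC(=O)CC[C@H]1[C@]3(C(=O)OC)CC[C@H](O[Si](C)(C)C(C)(C)C)[C@@](C)(C(=O)OC)[C@H]3[C@H]2C(=O)OC | intermediate
18 | 1,2,4-trioxolane (secondary ozonide) of the allyl group of 17 | C4(OCOO4)C[C@]12CC(=O)CC[C@H]1[C@]3(C(=O)OC)CC[C@H](O[Si](C)(C)C(C)(C)C)[C@@](C)(C(=O)OC)[C@H]3[C@H]2C(=O)OC | intermediate
19 | 8β-(2-oxoethyl) 13-ketone (C16 aldehyde) | O=CC[C@]12CC(=O)CC[C@H]1[C@]3(C(=O)OC)CC[C@H](O[Si](C)(C)C(C)(C)C)[C@@](C)(C(=O)OC)[C@H]3[C@H]2C(=O)OC | intermediate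
20 | 8β-propargyl 13-ketone | C#CC[C@]12CC(=O)CC[C@H]1[C@]3(C(=O)OC)CC[C@H](O[Si](C)(C)C(C)(C)C)[C@@](C)(C(=O)OC)[C@H]3[C@H]2C(=O)OC | intermediate
21 | 6-epimer of the 3-O-TBS trimethyl ester of the target (tetracyclic 13-ol, 6α-CO2Me) | C=C1C[C@]23C[C@@]1(O)CC[C@H]2[C@]1(C(=O)OC)CC[C@H](O[Si](C)(C)C(C)(C)C)[C@@](C)(C(=O)OC)[C@H]1[C@H]3C(=O)OC | intermediate
22 | 3-O-TBS ether of the trimethyl ester of the target gibberellin | C=C1C[C@]23C[C@@]1(O)CC[C@H]2[C@]1(C(=O)OC)CC[C@H](O[Si](C)(C)C(C)(C)C)[C@@](C)(C(=O)OC)[C@H]1[C@@H]3C(=O)OC | intermediate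
23 | trimethyl ester of the target gibberellin (3β,13-diol) | C=C1C[C@]23C[C@@]1(O)CC[C@H]2[C@]1(C(=O)OC)CC[C@H](O)[C@@](C)(C(=O)OC)[C@H]1[C@@H]3C(=O)OC | intermediate
24 | target gibberellin, ent-3α,13-dihydroxygibberell-16-ene-7,19,20-trioic acid (3β,13-dihydroxy in the convention of the remark) | C=C1C[C@]23C[C@@]1(O)CC[C@H]2[C@]1(C(=O)O)CC[C@H](O)[C@@](C)(C(=O)O)[C@H]1[C@@H]3C(=O)O | target

**Step count and risks**
Total steps: 16. Longest linear sequence: 16 steps (from 1 and 2 to 24); 4, 11 and all reagents are commercial.

Steps most likely to fail: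

Step 2. What may go wrong: proton transfer from the acidic CH2 of 4 or from the ketone to the ester enolates, oligomerisation of 4, Claisen closure onto C19 in place of conjugate addition, or poor facial control in the ring-A closure. Fallback, setting out from 3 and coming back at 7: 3 is converted with TBSOTf and Et3N into the silyl enol ether F1. F1 and 4 are combined under silyl-transfer (double Mukaiyama–Michael) conditions with catalytic TBSNTf2 in CH2Cl2 at −78 °C, so that no free enolate is present: the first addition gives the acyclic silyl ketene acetal F2, which is not isolated and closes ring A to the ring-A silyl ketene acetal F3. Anhydrous fluoride, (Me2N)3S+ Me3SiF2− in THF at −78 °C, then unmasks the C6 enolate regiospecifically as its tris(dimethylamino)sulfonium salt F4, which is not isolated and undergoes the Dieckmann closure to 7.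

Step 6. What may go wrong: incomplete second deprotonation at the hindered C9 or poor facial discrimination in the protonation. Fallback, setting out from 10 and coming back at 13: the dianion of 10 (LiN(i-Pr)2, THF, −78 °C) is added to 2-(2-methyl-1,3-dioxolan-2-yl)acetaldehyde to give the aldol F5, which is converted with MsCl and Et3N into the mesylate F6 and eliminated with DBU to the exocyclic enone F7. Hydrogenation (H2, Pd/C, EtOAc) should deliver hydrogen to C9 from the open β face and give 13.

Step 10. What may go wrong: γ-deprotonation at the doubly allylic C15 with migration of the allyl double bond into conjugation, or failure or reversal of the conjugate addition at the fully substituted C8. Fallback, setting out from 13 and coming back at 22: PPTS in wet THF unmasks the methyl ketone F8 as in step 9, and TsOH in toluene at reflux with removal of water effects intramolecular aldol condensation of C14 onto the C8 carbonyl, giving the ring-C enone F9 (13-oxo, C8=C14). Conjugate propargylation with allenylSnBu3 and TiCl4 in CH2Cl2 at −78 °C then creates the quaternary C8 and gives the propargyl ketone F10, the C6 epimer of 20 with the 6β ester retained. F10 is cyclised under the conditions of step 13 to give 22 directly, so that steps 11, 12 and 14 are not needed. This relies on attack on the ring-C enone from the β face, but that face of C8 is flanked by the 6β ester, so the C8 selectivity is less secure than with the tether.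

**Further compounds**
F1 | step 2 | TBS enol ether of 3, dimethyl (2E,4S)-4-[1-(tert-butyldimethylsilyloxy)ethenyl]-4-methylpent-2-enedioate | C=C(O[Si](C)(C)C(C)(C)C)[C@@](C)(C(=O)OC)/C=C/C(=O)OC
F2 | step 2 | acyclic Michael adduct of F1 and 4 carrying the C10 ester as its TBS ketene acetal (silyl analogue of 5) | COC(=O)CC(CCC(=O)[C@@](C)(C(=O)OC)/C=C/C(=O)OC)=C(O[Si](C)(C)C(C)(C)C)OC
F3 | step 2 | ring-A cyclohexanone carrying the C6 ester as its TBS ketene acetal (silyl analogue of 6) | COC(=O)C[C@]1(C(=O)OC)CCC(=O)[C@@](C)(C(=O)OC)[C@H]1C=C(O[Si](C)(C)C(C)(C)C)OC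
F4 | step 2 | tris(dimethylamino)sulfonium C6 ester enolate of the ring-A cyclohexanone (sulfonium counterpart of 6) | COC(=O)C[C@]1(C(=O)OC)CCC(=O)[C@@](C)(C(=O)OC)[C@H]1C=C([O-])OC.CN(C)[S+](N(C)C)N(C)C
F5 | step 6 | aldol adduct of 10 at C9 with 2-(2-methyl-1,3-dioxolan-2-yl)acetaldehyde (mixture at C9 and C11) | O=C1C(C(O)CC3(C)OCCO3)[C@]2(C(=O)OC)CC[C@H](O[Si](C)(C)C(C)(C)C)[C@@](C)(C(=O)OC)[C@H]2[C@@H]1C(=O)OC
F6 | step 6 | C11 mesylate of F5 | O=C1C(C(OS(C)(=O)=O)CC3(C)OCCO3)[C@]2(C(=O)OC)CC[C@H](O[Si](C)(C)C(C)(C)C)[C@@](C)(C(=O)OC)[C@H]2[C@@H]1C(=O)OC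
F7 | step 6 | (E)-9(11)-alkylidene β-keto triester from elimination of F6 | O=C1/C(=C/CC3(C)OCCO3)[C@]2(C(=O)OC)CC[C@H](O[Si](C)(C)C(C)(C)C)[C@@](C)(C(=O)OC)[C@H]2[C@@H]1C(=O)OC
F8 | step 10 | β-keto triester 13 with the ketal removed (3-oxobutyl chain at C9α) | O=C1[C@@H](CCC(C)=O)[C@]2(C(=O)OC)CC[C@H](O[Si](C)(C)C(C)(C)C)[C@@](C)(C(=O)OC)[C@H]2[C@@H]1C(=O)OC
F9 | step 10 | ABC tricyclic enone (13-oxo, C8=C14, H-9β, 6β-CO2Me, 3β-OTBS) | O=C1C=C2[C@@H](CC1)[C@]3(C(=O)OC)CC[C@H](O[Si](C)(C)C(C)(C)C)[C@@](C)(C(=O)OC)[C@H]3[C@@H]2C(=O)OC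
F10 | step 10 | 8β-propargyl 13-ketone with the 6β ester (C6 epimer of 20) | C#CC[C@]12CC(=O)CC[C@H]1[C@]3(C(=O)OC)CC[C@H](O[Si](C)(C)C(C)(C)C)[C@@](C)(C(=O)OC)[C@H]3[C@@H]2C(=O)OC
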